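Ring B of the target (C1–C4, C4a, C8a) carries oxygen at C1 and the naphthyl group at C4. This 1,4-pattern is read as a 4-acetoxy-1-tetralone. With C4 as a ketone, C3 is a stabilised phenacyl radical. It adds to vinyl acetate (C3–C2), and the α-acetoxy radical at C1 closes onto C8a, the only free ortho position of ring A because C5 bears OMe. One xanthate-transfer operation thus builds ring B from an acyclic S-phenacyl xanthate. Lipase resolution then feeds both halves: the (S)-acetate becomes the tetralol, and the (R)-alcohol is aromatised to 8-methoxy-1-naphthol. C4 is set by hydride delivery from a silane tethered to O–C1.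

Key step: step 2

Remark: the Why lines use target numbering for all intermediates. C1 is the carbinol carbon, C2 and C3 the methylenes, C4 the diarylmethine carbon, C4a and C8a the ring-fusion carbons, and C5 the OMe-bearing carbon of ring A. Primed numbers belong to the naphthol unit.

Step 1
Reactants: 1 2-bromo-1-(2-methoxyphenyl)ethan-1-one
Product: 2 O-ethyl S-[2-(2-methoxyphenyl)-2-oxoethyl] dithiocarbonate
Conditions: KSC(=S)OEt, acetone, 0 °C to rt
Reagents that add atoms: potassium O-ethyl dithiocarbonate, CCOC(=S)[S-].[K+]
Why: SN2 displacement of the activated α-bromide by the soft sulfur of the xanthate salt should be fast and clean, and no stereocentre is involved.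

Step 2
Reactants: 2 O-ethyl S-[2-(2-methoxyphenyl)-2-oxoethyl] dithiocarbonate; 3 vinyl acetate
Product: 5 (±)-5-methoxy-4-oxo-1,2,3,4-tetrahydronaphthalen-1-yl acetate, via geminal acetoxy xanthate 4 (not isolated)
Conditions: 3 (1.5 equiv), dilauroyl peroxide (5 mol% portions), ClCH2CH2Cl, reflux, until 2 is consumed; then in the same flask residual 3 distilled out, dilution with ClCH2CH2Cl, dilauroyl peroxide (20 mol% portions, 1.2 equiv in all), reflux
Reagents that add atoms: none
Why: Undecyl radicals from the peroxide release the electrophilic phenacyl radical (C3) from 2, which adds to the unsubstituted terminus of electron-rich 3 (bond C3–C2), and the α-acetoxy radical at C1 is stored reversibly as adduct 4 by degenerate xanthate transfer. With a full equivalent of peroxide the C1 radical, regenerated again and again from 4, has the lifetime needed to attack C8a of ring A (bond C8a–C1), and the cyclohexadienyl radical is oxidised by the peroxide and loses a proton to restore the arene. The closest known reaction type is the xanthate-transfer radical addition/cyclisation of S-phenacyl xanthates and vinyl esters to 4-acyloxy-1-tetralones, a formal [4+2] radical annulation that ends in a homolytic aromatic substitution. Ring B closes as a six-membered ring by ortho attack of the C1 radical on the arene (6-exo with respect to the C8–C8a bond). The one new stereocentre, C1, is under no control and forms as a racemate, which step 3 turns to account. The step needs terminal regioselectivity (polarity match and sterics), mono-addition instead of telomerisation (2 is a better radical trap than 4, and residual 3 is removed before ring closure) and closure at C8a only (the second ortho position, C5, is blocked by OMe).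

Step 3
Reactants: 5 (±)-5-methoxy-4-oxo-1,2,3,4-tetrahydronaphthalen-1-yl acetate
Product: 6 (1S)-5-methoxy-4-oxo-1,2,3,4-tetrahydronaphthalen-1-yl acetate and 7 (4R)-4-hydroxy-8-methoxy-3,4-dihydronaphthalen-1(2H)-one
Conditions: Burkholderia cepacia lipase (Amano PS), phosphate buffer pH 7/MTBE, 30 °C, stopped slightly past half conversion; chromatographic separation
Reagents that add atoms: none
Why: In this lipase-catalysed kinetic resolution by enantioselective hydrolysis, the empirical size model of the lipase pocket (aryl flank large, CH2 flank medium) predicts fast deacylation of the (R)-ester, as is known for 1-tetralyl and 4-oxo-1-tetralyl esters, so the (1S)-acetate with the C1 configuration of the target should remain.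

Step 4
Reactants: 7 (4R)-4-hydroxy-8-methoxy-3,4-dihydronaphthalen-1(2H)-one
Product: 8 8-methoxynaphthalen-1-ol
Conditions: p-TsOH·H2O (cat.), toluene, reflux
Reagents that add atoms: none
Why: Acid-catalysed dehydration of the benzylic alcohol gives the 2H-naphthalen-1-one, which tautomerises to the naphthol (dehydrative aromatisation), so the unwanted enantiomer supplies the achiral half of the target.

Step 5
Reactants: 8 8-methoxynaphthalen-1-ol
Product: 9 1-methoxy-8-(methoxymethoxy)naphthalene
Conditions: NaH, MOMCl, DMF, 0 °C to rt
Reagents that add atoms: chloromethyl methyl ether, COCCl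
Why: Williamson-type O-alkylation of the sodium naphtholate installs the MOM acetal, which serves both as protecting group and as ortho-directing group for step 8.

Step 6
Reactants: 6 (1S)-5-methoxy-4-oxo-1,2,3,4-tetrahydronaphthalen-1-yl acetate
Product: 10 (4S)-4-hydroxy-8-methoxy-3,4-dihydronaphthalen-1(2H)-one
Conditions: K2CO3 (cat.), MeOH, 0 °C
Reagents that add atoms: none
Why: Base-catalysed transesterification cleaves the acetate at the acyl carbon, so the C1–O bond and its configuration are untouched.

Step 7
Reactants: 10 (4S)-4-hydroxy-8-methoxy-3,4-dihydronaphthalen-1(2H)-one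
Product: 11 (4S)-4-[(di-tert-butylsilyl)oxy]-8-methoxy-3,4-dihydronaphthalen-1(2H)-one
Conditions: t-Bu2SiHCl, imidazole, DMF, rt
Reagents that add atoms: di-tert-butylchlorosilane, CC(C)(C)[SiH](Cl)C(C)(C)C
Why: O-silylation (substitution at silicon, retention at C1) gives a hindered hydridosilyl ether that protects O–C1 against the aryllithium and carries the hydride used in step 9.

Step 8
Reactants: 9 1-methoxy-8-(methoxymethoxy)naphthalene; 11 (4S)-4-[(di-tert-butylsilyl)oxy]-8-methoxy-3,4-dihydronaphthalen-1(2H)-one
Product: 13 (4S)-4-[(di-tert-butylsilyl)oxy]-8-methoxy-1-[8-methoxy-1-(methoxymethoxy)naphthalen-2-yl]-1,2,3,4-tetrahydronaphthalen-1-ol (both epimers at the new carbinol carbon), via 2-lithionaphthalene 12 (not isolated)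
Conditions: 9, n-BuLi, TMEDA, THF, 0 °C; then 11 premixed with LaCl3·2LiCl, THF, −78 to −20 °C; aq NH4Cl
Reagents that add atoms: none
Why: Directed ortho-metalation places lithium at C2' (OMOM is the stronger director and the peri position is occupied by OMe), and 1,2-addition to the ketone, activated and kept from enolising by the lanthanum salt, forms the C4–C2' bond; the carbinol centre forms as an epimer mixture, which does not matter because it is ionised in step 9.

Step 9
Reactants: 13 (4S)-4-[(di-tert-butylsilyl)oxy]-8-methoxy-1-[8-methoxy-1-(methoxymethoxy)naphthalen-2-yl]-1,2,3,4-tetrahydronaphthalen-1-ol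
Product: 16 target, via C4 carbenium ion 14 (not isolated), via silyl trifluoroacetate 15 (not isolated)
Conditions: CF3CO2H, CH2Cl2, −20 °C to rt; concentration; HF·pyridine, THF, 0 °C to rt
Reagents that add atoms: none
Why: In this intramolecular ionic hydrogenation the acid ionises only the tertiary, doubly benzylic C4 carbinol (its cation is stabilised by the ortho OMe of ring A and the alkoxynaphthyl group, whereas C1–O sits meta to OMe and stays bound), and the Si–H held on O–C1 can reach planar C4 only from the face bearing that oxygen, so H enters cis to O and the naphthyl group ends trans, which with (1S) fixes (4R); the same acid removes the MOM acetal and HF·pyridine cleaves the spent silyl group with retention at C1.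

Compound list
1 | 2-bromo-1-(2-methoxyphenyl)ethan-1-one | COc1ccccc1C(=O)CBr | starting material
2 | O-ethyl S-[2-(2-methoxyphenyl)-2-oxoethyl] dithiocarbonate | CCOC(=S)SCC(=O)c1ccccc1OC | intermediate
3 | vinyl acetate | C=COC(C)=O | starting material
4 | 1-[(ethoxycarbonothioyl)sulfanyl]-4-(2-methoxyphenyl)-4-oxobutyl acetate (racemic, not isolated) | CCOC(=S)SC(CCC(=O)c1ccccc1OC)OC(C)=O | intermediate
5 | (±)-5-methoxy-4-oxo-1,2,3,4-tetrahydronaphthalen-1-yl acetate | COc1cccc2c1C(=O)CCC2OC(C)=O | intermediate
6 | (1S)-5-methoxy-4-oxo-1,2,3,4-tetrahydronaphthalen-1-yl acetate | COc1cccc2c1C(=O)CC[C@@H]2OC(C)=O | intermediate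
7 | (4R)-4-hydroxy-8-methoxy-3,4-dihydronaphthalen-1(2H)-one | COc1cccc2c1C(=O)CC[C@H]2O | intermediate
8 | 8-methoxynaphthalen-1-ol | COc1cccc2cccc(O)c12 | intermediate
9 | 1-methoxy-8-(methoxymethoxy)naphthalene | COCOc1cccc2cccc(OC)c12 | intermediate
10 | (4S)-4-hydroxy-8-methoxy-3,4-dihydronaphthalen-1(2H)-one | COc1cccc2c1C(=O)CC[C@@H]2O | intermediate
11 | (4S)-4-[(di-tert-butylsilyl)oxy]-8-methoxy-3,4-dihydronaphthalen-1(2H)-one | COc1cccc2c1C(=O)CC[C@@H]2O[SiH](C(C)(C)C)C(C)(C)C | intermediate
12 | [8-methoxy-1-(methoxymethoxy)naphthalen-2-yl]lithium (not isolated) | COCOc1c([Li])ccc2cccc(OC)c12 | intermediate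
13 | (4S)-4-[(di-tert-butylsilyl)oxy]-8-methoxy-1-[8-methoxy-1-(methoxymethoxy)naphthalen-2-yl]-1,2,3,4-tetrahydronaphthalen-1-ol, both epimers at the carbinol carbon | COc1cccc2c1C(O)(c1ccc3cccc(OC)c3c1OCOC)CC[C@@H]2O[SiH](C(C)(C)C)C(C)(C)C | intermediate
14 | diarylcarbenium ion at C4 bearing the (1S)-di-tert-butylsilyloxy group, trifluoroacetate counter-ion (not isolated) | COc1cccc2c1[C+](c1ccc3cccc(OC)c3c1OCOC)CC[C@@H]2O[SiH](C(C)(C)C)C(C)(C)C.[O-]C(=O)C(F)(F)F | intermediate
15 | di-tert-butyl{[(1S,4R)-4-(1-hydroxy-8-methoxynaphthalen-2-yl)-5-methoxy-1,2,3,4-tetrahydronaphthalen-1-yl]oxy}silyl trifluoroacetate (not isolated) | COc1cccc2c1[C@@H](c1ccc3cccc(OC)c3c1O)CC[C@@H]2O[Si](OC(=O)C(F)(F)F)(C(C)(C)C)C(C)(C)C | intermediate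
16 | (1S,4R)-4-(1-hydroxy-8-methoxynaphthalen-2-yl)-5-methoxy-1,2,3,4-tetrahydronaphthalen-1-ol (OH and naphthyl trans) | COc1cccc2c1[C@@H](c1ccc3cccc(OC)c3c1O)CC[C@@H]2O | target

Total step count: 9.
Longest linear sequence: 7 (steps 1, 2, 3, 6, 7, 8, 9). The branch 1, 2, 3, 4, 5, 8, 9 has the same length.

Steps most likely to fail

**Step 2.**
- Risks: vinyl acetate may telomerise by repeated xanthate transfer. The C1 radical may abstract hydrogen prematurely. Attack on ring A may be sluggish because its carbonyl group is twisted by the ortho OMe.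
- Fallback: it sets out from 1, comes back at 5, and makes the same two bonds one after the other by polar chemistry.
- Alkylation of NaCH(CO2Et)2 with 1 in THF forms C3–C2 and gives keto malonate F1.
- Saponification with aq NaOH and thermal decarboxylation give 4-(2-methoxyphenyl)-4-oxobutanoic acid F2.
- Hydrogenolysis of the aryl ketone (H2, Pd/C, AcOH, cat. HClO4) gives 4-(2-methoxyphenyl)butanoic acid F3.
- Friedel–Crafts acylation in P2O5/MeSO3H closes C8a–C1 to 5-methoxy-1-tetralone F4.
- NaBH4 in MeOH gives the racemic 5-methoxytetral-1-ol F5, and Ac2O/pyridine gives its acetate F6.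
- Benzylic oxidation of the C4 methylene with CrO3 in AcOH gives 5.

**Step 8.**
- Risks: the basic aryllithium may enolise the ketone. The peri OMe group may block the carbonyl carbon sterically. Some lithiation may occur ortho to OMe instead of ortho to OMOM.
- Fallback: it sets out from 11 and 12, comes back at 14, and replaces carbonyl addition by an sp2–sp2 cross-coupling.
- KN(SiMe3)2 and PhNTf2 in THF at −78 °C convert 11 into enol triflate F7.
- ZnCl2 converts 12 into arylzinc chloride F8.
- Negishi coupling (Pd(OAc)2, SPhos, THF, 50 °C) gives dihydronaphthalene F9.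
- Under the acid conditions of step 9, F9 is protonated at C3 to give the same carbenium ion 14.

**Step 9.**
- Risks: loss of a proton from C3 followed by ionisation at C1 and aromatisation to a 1-arylnaphthalene may outrun hydride transfer. The cation may be captured by O–C1. The freed naphthol may be alkylated by the released formaldehyde equivalent.
- Fallback: it sets out from 13, comes back at 16, and replaces the cationic reduction by a hydroxyl-directed homogeneous hydrogenation under neutral conditions.
- Catalytic pyridinium p-toluenesulfonate in CH2Cl2 dehydrates 13 to dihydronaphthalene F9.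
- Bu4NF in THF frees the homoallylic alcohol F10.
- H2 with [Ir(cod)(PCy3)(py)]PF6 in CH2Cl2 delivers hydrogen from the face of the coordinating C1–OH and gives the trans MOM ether F11.
- Catalytic HCl in MeOH at 0 °C to rt removes the acetal to give 16.

Further compounds
F1 | step 2 | diethyl 2-[2-(2-methoxyphenyl)-2-oxoethyl]propanedioate | CCOC(=O)C(CC(=O)c1ccccc1OC)C(=O)OCC
F2 | step 2 | 4-(2-methoxyphenyl)-4-oxobutanoic acid | COc1ccccc1C(=O)CCC(=O)O
F3 | step 2 | 4-(2-methoxyphenyl)butanoic acid | COc1ccccc1CCCC(=O)O
F4 | step 2 | 5-methoxy-3,4-dihydronaphthalen-1(2H)-one | COc1cccc2c1CCCC2=O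
F5 | step 2 | (±)-5-methoxy-1,2,3,4-tetrahydronaphthalen-1-ol | COc1cccc2c1CCCC2O
F6 | step 2 | (±)-5-methoxy-1,2,3,4-tetrahydronaphthalen-1-yl acetate | COc1cccc2c1CCCC2OC(C)=O
F7 | step 8 | (4S)-4-[(di-tert-butylsilyl)oxy]-8-methoxy-3,4-dihydronaphthalen-1-yl trifluoromethanesulfonate | COc1cccc2c1C(OS(=O)(=O)C(F)(F)F)=CC[C@@H]2O[SiH](C(C)(C)C)C(C)(C)C
F8 | step 8 | chloro[8-methoxy-1-(methoxymethoxy)naphthalen-2-yl]zinc | COCOc1c([Zn]Cl)ccc2cccc(OC)c12
F9 | step 8 | di-tert-butyl({(1S)-5-methoxy-4-[8-methoxy-1-(methoxymethoxy)naphthalen-2-yl]-1,2-dihydronaphthalen-1-yl}oxy)silane | COc1cccc2c1C(c1ccc3cccc(OC)c3c1OCOC)=CC[C@@H]2O[SiH](C(C)(C)C)C(C)(C)C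
F10 | step 9 | (1S)-5-methoxy-4-[8-methoxy-1-(methoxymethoxy)naphthalen-2-yl]-1,2-dihydronaphthalen-1-ol | COc1cccc2c1C(c1ccc3cccc(OC)c3c1OCOC)=CC[C@@H]2O
F11 | step 9 | (1S,4R)-5-methoxy-4-[8-methoxy-1-(methoxymethoxy)naphthalen-2-yl]-1,2,3,4-tetrahydronaphthalen-1-ol | COc1cccc2c1[C@@H](c1ccc3cccc(OC)c3c1OCOC)CC[C@@H]2O
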